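**Retrosynthetic overview** (labdane numbering)
1. Enabling feature: the C10–C9–C8 edge of ring B carries a 4-pentenal unit, O=C20H–C10(quaternary)–C9H–C8(=C17H2). This γ,δ-unsaturated carbonyl array is a Claisen retron. Joining C20 to C17 through oxygen turns ring B into an eight-membered lactone (C20–O–C17–C8–C7–C6–C5–C10) with an exocyclic Z-C8=C9 bond.
2. Key disconnection C9–C10: an Ireland–Claisen ring contraction of that lactone closes ring B and creates C9, quaternary C10, the trans A/B fusion and the C8 methylene in one operation. Only C20 acid → aldehyde and unmasking of the butenolide follow.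
3. The lactone is cut at C20–O (Shiina lactonisation) and C7–C8 (B-alkyl Suzuki–Miyaura coupling) into a ring A acid and a vinyl iodide. The iodide holds the five-membered lactone ring as its α-phenylthio derivative, which has no α-hydrogen and is therefore base-proof.
4. Ring A: an enantioselective iminium-catalysed Diels–Alder reaction sets C5. C4 follows by enolate methylation anti to the C5 vinyl group.
5. Ring order: five-membered lactone (bought closed) → ring A (step 3) → temporary eight-membered lactone (step 17) → ring B (step 18, last ring closed).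

Key step: step 18

Remark on numbering: ring A = C1–C5 and C10; ring B = C5–C10; C11–C12 side chain; C13–C16 five-membered lactone; C17 methylene carbon; C18 methyl; C19 ester carbon; C20 formyl carbon.
Assumption: the sulfur-bearing carbon C13 is carried as a mixture of both configurations and is left undefined in the SMILES, because it becomes sp2 in step 20.

**Step 1**
Reactants: 1 (2E)-penta-2,4-dienoic acid
Product: 2 (2E)-penta-2,4-dien-1-ol
Conditions: LiAlH4, Et2O, 0 °C to rt; then H2O
Reagents that add atoms: none
Why: Hydride reduction of the acid by LiAlH4 is a 1,2-process that gives the primary alcohol and leaves the conjugated E-diene untouched.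

**Step 2**
Reactants: 2 (2E)-penta-2,4-dien-1-ol
Product: 3 tert-butyl[(2E)-penta-2,4-dien-1-yloxy]diphenylsilane
Conditions: TBDPSCl, imidazole, CH2Cl2, 0 °C to rt
Reagents that add atoms: tert-butyl(chloro)diphenylsilane, CC(C)(C)[Si](Cl)(c1ccccc1)c1ccccc1
Why: Silyl ether formation at the only hydroxyl group gives an acid-tolerant and base-stable mask for the later C20 carbon.

**Step 3**
Reactants: 3 tert-butyl[(2E)-penta-2,4-dien-1-yloxy]diphenylsilane; 4 methyl (2E)-4-oxobut-2-enoate
Product: 5 methyl (1R,5R,6R)-5-[(tert-butyldiphenylsilyl)oxymethyl]-6-formylcyclohex-3-ene-1-carboxylate (CHO cis to CH2OSi and trans to CO2Me)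
Conditions: (5R)-5-benzyl-2,2,3-trimethylimidazolidin-4-one hydrochloride (20 mol %), MeCN/H2O 95:5, −10 °C to rt
Reagents that add atoms: none
Why: In this iminium-catalysed enantioselective Diels–Alder reaction the benzyl group shields one face of the E-iminium ion of 4 so that the diene bonds to the Re face of the formyl-bearing carbon (sets C5), the substituted diene terminus bonds next to that carbon ("ortho" rule), the endo mode puts CH2OSi cis to CHO, and the centres at C4 and C10 are placeholders erased in steps 6 and 18.

**Step 4**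
Reactants: 5 Diels–Alder adduct
Product: 6 methyl (1R,2R,3R)-3-[(tert-butyldiphenylsilyl)oxymethyl]-2-formylcyclohexane-1-carboxylate
Conditions: H2 (1 atm), Pd/C, EtOAc, rt
Reagents that add atoms: none
Why: Heterogeneous hydrogenation saturates the only C=C bond while aldehyde, ester and silyl ether persist, and it has to precede the introduction of the vinyl group.

**Step 5**
Reactants: 6 saturated aldehyde
Product: 7 methyl (1R,2R,3R)-3-[(tert-butyldiphenylsilyl)oxymethyl]-2-vinylcyclohexane-1-carboxylate
Conditions: Ph3PCH3Br, KHMDS, THF, −78 to 0 °C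
Reagents that add atoms: methyltriphenylphosphonium bromide, C[P+](c1ccccc1)(c1ccccc1)c1ccccc1.[Br-]
Why: Wittig methylenation with the non-stabilised ylide at low temperature turns CHO into the C6=C7 vinyl group without epimerising C5.

**Step 6**
Reactants: 7 vinyl ester
Product: 9 methyl (1S,2R,3R)-3-[(tert-butyldiphenylsilyl)oxymethyl]-1-methyl-2-vinylcyclohexane-1-carboxylate, via lithium enolate 8 (not isolated)
Conditions: LDA, THF, −78 °C; MeI, DMPU, −78 to −30 °C
Reagents that add atoms: iodomethane, CI
Why: In this ester enolate alkylation allylic 1,3-strain holds the C5 vinyl group of exocyclic enolate 8 axial, so MeI enters from the opposite face and the methyl group ends trans and the ester cis to the vinyl group (4S quaternary centre).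

**Step 7**
Reactants: 9 C4-methylated ester
Product: 10 methyl (1S,2R,3R)-3-(hydroxymethyl)-1-methyl-2-vinylcyclohexane-1-carboxylate
Conditions: HF·pyridine, THF, 0 °C to rt
Reagents that add atoms: none
Why: Fluoride-mediated Si–O cleavage under non-basic conditions frees the primary alcohol without translactonisation onto the neighbouring ester.

**Step 8**
Reactants: 10 primary alcohol
Product: 11 (1R,2R,3S)-3-(methoxycarbonyl)-3-methyl-2-vinylcyclohexane-1-carboxylic acid (ring A acid)
Conditions: TEMPO (cat.), PhI(OAc)2, MeCN/H2O, rt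
Reagents that add atoms: water, O
Why: Oxoammonium (TEMPO) oxidation in wet acetonitrile takes the primary alcohol through the aldehyde hydrate to the acid and spares the vinyl group, and the C10 configuration is of no consequence.

**Step 9**
Reactants: 12 3-bromooxolan-2-one (α-bromo-γ-butyrolactone, racemic)
Product: 13 3-(phenylsulfanyl)oxolan-2-one
Conditions: PhSH, Et3N, CH2Cl2, 0 °C to rt
Reagents that add atoms: benzenethiol, Sc1ccccc1
Why: SN2 displacement of the activated α-bromide by thiolate installs the group that later delivers the butenolide double bond.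

**Step 10**
Reactants: 14 tert-butyldimethyl(prop-2-yn-1-yloxy)silane
Product: 16 5-[(tert-butyldimethylsilyl)oxy]pent-3-yn-1-ol, via lithium acetylide 15 (not isolated)
Conditions: n-BuLi, THF, −78 °C; oxirane, DMPU, −78 °C to rt; then H2O
Reagents that add atoms: oxirane, C1CO1
Why: SN2 opening of oxirane by the lithium acetylide adds C11 and C12 and gives the homopropargylic alcohol.

**Step 11**
Reactants: 16 homopropargylic alcohol
Product: 17 tert-butyl[(5-iodopent-2-yn-1-yl)oxy]dimethylsilane
Conditions: I2, PPh3, imidazole, CH2Cl2, 0 °C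
Reagents that add atoms: iodine, II
Why: Appel-type iodination converts the primary alcohol into the iodide under neutral conditions that leave the silyl ether and the alkyne alone.

**Step 12**
Reactants: 13 3-(phenylsulfanyl)oxolan-2-one; 17 homopropargylic iodide
Product: 19 3-{5-[(tert-butyldimethylsilyl)oxy]pent-3-yn-1-yl}-3-(phenylsulfanyl)oxolan-2-one, via sodium enolate 18 (not isolated)
Conditions: NaH, DMF, 0 °C; then 17, 0 °C to rt
Reagents that add atoms: none
Why: SN2 alkylation of the soft sulfur-stabilised lactone enolate forms C12–C13 and leaves a lactone without α-hydrogen, which serves as a base-proof masked butenolide.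

**Step 13**
Reactants: 19 alkylated lactone
Product: 20 3-(5-hydroxypent-3-yn-1-yl)-3-(phenylsulfanyl)oxolan-2-one
Conditions: HF·pyridine, THF, 0 °C
Reagents that add atoms: none
Why: Fluoride cleavage of the primary silyl ether frees the propargylic alcohol without opening the lactone.

**Step 14**
Reactants: 20 alkynol
Product: 21 3-[(3E)-5-hydroxy-4-(tributylstannyl)pent-3-en-1-yl]-3-(phenylsulfanyl)oxolan-2-one
Conditions: Bu3SnH, PdCl2(PPh3)2 (cat.), THF, 0 °C to rt
Reagents that add atoms: tributylstannane, CCCC[SnH](CCCC)CCCC
Why: Palladium-catalysed hydrostannation is a syn addition in which the propargylic oxygen directs tin to the neighbouring alkyne carbon (C8), which fixes the C11 chain cis to CH2OH, and the distal regioisomer is removed by chromatography.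

**Step 15**
Reactants: 21 vinylstannane
Product: 22 3-[(3E)-5-hydroxy-4-iodopent-3-en-1-yl]-3-(phenylsulfanyl)oxolan-2-one (vinyl iodide)
Conditions: I2, CH2Cl2, 0 °C
Reagents that add atoms: iodine, II
Why: Iododestannylation replaces tin by iodine with retention of the alkene geometry.

**Step 16**
Reactants: 11 ring A acid; 22 vinyl iodide
Product: 24 (1R,2R,3S)-2-{(3Z)-3-(hydroxymethyl)-6-[2-oxo-3-(phenylsulfanyl)oxolan-3-yl]hex-3-en-1-yl}-3-(methoxycarbonyl)-3-methylcyclohexane-1-carboxylic acid (seco acid), via bis-boron adduct 23 (not isolated)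
Conditions: 9-BBN (2.2 equiv), THF, rt; then H2O, 22, PdCl2(dppf) (cat.), AsPh3, Cs2CO3, DMF, rt; acidic work-up
Reagents that add atoms: 9-borabicyclo[3.3.1]nonane, B1C2CCCC1CCC2 (its atoms stay only in intermediate 23)
Why: Anti-Markovnikov hydroboration of the vinyl group, with the acid held in situ as an acyloxyborane that 9-BBN reduces only very slowly, followed by B-alkyl Suzuki–Miyaura coupling forms C7–C8 with retention of the alkene geometry (Z-C8=C9).

**Step 17**
Reactants: 24 seco acid
Product: 25 eight-membered lactone (C20–O–C17 ester bridge; ring fused to ring A at C5–C10; Z-alkylidene on C8)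
Conditions: MNBA, DMAP, CH2Cl2, high dilution (slow addition of 24), rt
Reagents that add atoms: none
Why: Shiina macrolactonisation through the mixed anhydride and acylpyridinium ion has eight-membered lactones within its known scope, ring A and the sp2 carbon C8 remove rotors from the chain, and any epimerisation at C10 is harmless.

**Step 18**
Reactants: 25 eight-membered lactone
Product: 28 ring B acid (trans-decalin; C20 carboxylic acid on C10; C8 exocyclic methylene; C13 phenylthio lactone), via silyl ketene acetal 26 (not isolated), via trimethylsilyl ester 27 (not isolated)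
Conditions: LDA, TMSCl (present from the start), THF, −78 °C; toluene, rt to 80 °C; then 1 M HCl, THF
Reagents that add atoms: chlorotrimethylsilane, C[Si](C)(C)Cl (its atoms stay only in intermediates 26 and 27)
Why: Proposed new method: LDA in the presence of TMSCl removes the only acidic proton (C10–H) and gives the endocyclic silyl ketene acetal 26, in which the eight-membered ring forces C5 and the ring oxygen cis on C10=C20; on warming 26 undergoes a concerted suprafacial [3,3]-sigmatropic shift (Ireland–Claisen rearrangement) that breaks O–C17, forms C9–C10 and moves the alkene from C8=C9 to C8=C17, and acid hydrolysis of silyl ester 27 gives 28. The closest known reaction type is the alicyclic Ireland–Claisen ring contraction of macrolactone silyl ketene acetals whose alkene lies inside the ring (loss of four ring atoms); not yet shown is the case used here, an alkylidene group exocyclic on the carbon next to the carbinol carbon, which contracts the ring by only two atoms. Ring B (C5–C6–C7–C8–C9–C10) closes transannularly, C9 bridging C8 and C10 that face each other across the eight-membered ring, through a transition state shaped like a twin-chair 3-oxabicyclo[3.3.1]nonane in which the pericyclic six-atom array is a chair; a boat array cannot be spanned by the C5–C6–C7 tether. C9 is set by the Z geometry of C8=C9 within this enforced chair: the C11 chain, trans to C7, becomes equatorial on ring B and H9 becomes axial and anti to C20. C10 is set by C5 and quaternary C4: C9 has to come in along the equatorial trajectory of ring A, which gives the trans-decalin with C20 axial, because the axial trajectory leading to the cis-decalin collides with the syn-axial substituent on C4. The step needs site-selective enolisation and survival of the other carbonyl groups, secured because the C4 ester and the α-phenylthio lactone carry no α-hydrogen, and it gains driving force from the release of medium-ring strain and the new C=O bond.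

**Step 19**
Reactants: 28 ring B acid
Product: 30 C20 aldehyde (methyl 20-oxo-13-phenylthio-labd-8(17)-en-16,15-olid-19-oate), via acid chloride 29 (not isolated)
Conditions: (COCl)2, DMF (cat.), CH2Cl2, 0 °C to rt; evaporate; LiAlH(Ot-Bu)3, THF, −78 °C
Reagents that add atoms: oxalyl chloride, ClC(=O)C(=O)Cl (its chlorine stays only in intermediate 29)
Why: The acid chloride is far more electrophilic than the hindered methyl ester and the lactone, and its reduction with the bulky, mild LiAlH(Ot-Bu)3 stops at the neopentyl aldehyde.

**Step 20**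
Reactants: 30 C20 aldehyde
Product: 32 methyl (4S,5R,9S,10S)-20-oxolabda-8(17),13-dien-16,15-olid-19-oate (CNP0175906.1), via sulfoxide 31 (not isolated)
Conditions: mCPBA (1.0 equiv), CH2Cl2, −78 °C; aq NaHCO3 wash; crude 31, toluene, 110 °C
Reagents that add atoms: 3-chloroperoxybenzoic acid, O=C(OO)c1cccc(Cl)c1 (its oxygen stays only in intermediate 31)
Why: Sulfide oxidation outruns epoxidation and aldehyde oxidation at −78 °C, and thermal syn-elimination of the α-sulfinyl lactone (sulfoxide pyrolysis) toward the ring CH2 gives the conjugated endocyclic butenolide and removes the undefined C13 centre.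

**Compound list**
1 | (2E)-penta-2,4-dienoic acid | C=C/C=C/C(=O)O | starting material
2 | (2E)-penta-2,4-dien-1-ol | C=C/C=C/CO | intermediate
3 | tert-butyl[(2E)-penta-2,4-dien-1-yloxy]diphenylsilane | C=C/C=C/CO[Si](c1ccccc1)(c1ccccc1)C(C)(C)C | intermediate
4 | methyl (2E)-4-oxobut-2-enoate | COC(=O)/C=C/C=O | starting material
5 | methyl (1R,5R,6R)-5-[(tert-butyldiphenylsilyl)oxymethyl]-6-formylcyclohex-3-ene-1-carboxylate | O=C[C@@H]1[C@H](CO[Si](c2ccccc2)(c2ccccc2)C(C)(C)C)C=CC[C@H]1C(=O)OC | intermediate
6 | methyl (1R,2R,3R)-3-[(tert-butyldiphenylsilyl)oxymethyl]-2-formylcyclohexane-1-carboxylate | O=C[C@@H]1[C@H](CO[Si](c2ccccc2)(c2ccccc2)C(C)(C)C)CCC[C@H]1C(=O)OC | intermediate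
7 | methyl (1R,2R,3R)-3-[(tert-butyldiphenylsilyl)oxymethyl]-2-vinylcyclohexane-1-carboxylate | C=C[C@@H]1[C@H](CO[Si](c2ccccc2)(c2ccccc2)C(C)(C)C)CCC[C@H]1C(=O)OC | intermediate
8 | lithium enolate of 7 (exocyclic at C4) | C=C[C@@H]1[C@H](CO[Si](c2ccccc2)(c2ccccc2)C(C)(C)C)CCCC1=C([O-])OC.[Li+] | intermediate
9 | methyl (1S,2R,3R)-3-[(tert-butyldiphenylsilyl)oxymethyl]-1-methyl-2-vinylcyclohexane-1-carboxylate | C=C[C@@H]1[C@H](CO[Si](c2ccccc2)(c2ccccc2)C(C)(C)C)CCC[C@]1(C)C(=O)OC | intermediate
10 | methyl (1S,2R,3R)-3-(hydroxymethyl)-1-methyl-2-vinylcyclohexane-1-carboxylate | C=C[C@@H]1[C@H](CO)CCC[C@]1(C)C(=O)OC | intermediate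
11 | (1R,2R,3S)-3-(methoxycarbonyl)-3-methyl-2-vinylcyclohexane-1-carboxylic acid | C=C[C@@H]1[C@H](C(=O)O)CCC[C@]1(C)C(=O)OC | intermediate
12 | 3-bromooxolan-2-one (racemic) | O=C1OCCC1Br | starting material
13 | 3-(phenylsulfanyl)oxolan-2-one (racemic) | O=C1OCCC1Sc1ccccc1 | intermediate
14 | tert-butyldimethyl(prop-2-yn-1-yloxy)silane | C#CCO[Si](C)(C)C(C)(C)C | starting material
15 | lithium acetylide of 14 | [Li+].[C-]#CCO[Si](C)(C)C(C)(C)C | intermediate
16 | 5-[(tert-butyldimethylsilyl)oxy]pent-3-yn-1-ol | OCCC#CCO[Si](C)(C)C(C)(C)C | intermediate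
17 | tert-butyl[(5-iodopent-2-yn-1-yl)oxy]dimethylsilane | ICCC#CCO[Si](C)(C)C(C)(C)C | intermediate
18 | sodium enolate of 13 | [Na+].[O-]C1=C(Sc2ccccc2)CCO1 | intermediate
19 | 3-{5-[(tert-butyldimethylsilyl)oxy]pent-3-yn-1-yl}-3-(phenylsulfanyl)oxolan-2-one | O=C1OCCC1(CCC#CCO[Si](C)(C)C(C)(C)C)Sc1ccccc1 | intermediate
20 | 3-(5-hydroxypent-3-yn-1-yl)-3-(phenylsulfanyl)oxolan-2-one | O=C1OCCC1(CCC#CCO)Sc1ccccc1 | intermediate
21 | 3-[(3E)-5-hydroxy-4-(tributylstannyl)pent-3-en-1-yl]-3-(phenylsulfanyl)oxolan-2-one | OC/C([Sn](CCCC)(CCCC)CCCC)=C\CCC1(Sc2ccccc2)CCOC1=O | intermediate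
22 | 3-[(3E)-5-hydroxy-4-iodopent-3-en-1-yl]-3-(phenylsulfanyl)oxolan-2-one | OC/C(I)=C\CCC1(Sc2ccccc2)CCOC1=O | intermediate
23 | bis-boron adduct of 11 (C7 B-alkyl-9-BBN, acid as acyloxy-9-BBN) | C1CC2CCCC(C1)B2CC[C@@H]1[C@H](C(=O)OB2C3CCCC2CCC3)CCC[C@]1(C)C(=O)OC | intermediate
24 | seco acid (Z-C8=C9, free C17 alcohol and C20 acid) | O=C1OCCC1(Sc1ccccc1)CC/C=C(\CO)CC[C@@H]1[C@H](C(=O)O)CCC[C@]1(C)C(=O)OC | intermediate
25 | eight-membered lactone fused to ring A at C5–C10, Z-alkylidene on C8 | O=C1OCCC1(Sc1ccccc1)CC/C=C1\COC(=O)[C@@H]2CCC[C@](C)(C(=O)OC)[C@@H]2CC1 | intermediate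
26 | endocyclic trimethylsilyl ketene acetal of 25 (C5 and ring oxygen cis on C10=C20) | O=C1OCCC1(Sc1ccccc1)CC/C=C1\CO/C(O[Si](C)(C)C)=C2/CCC[C@](C)(C(=O)OC)[C@@H]2CC1 | intermediate
27 | trimethylsilyl ester of 28 | C=C1CC[C@@H]2[C@](C(=O)O[Si](C)(C)C)(CCC[C@]2(C)C(=O)OC)[C@H]1CCC1(Sc2ccccc2)CCOC1=O | intermediate
28 | ring B acid (trans-decalin, C20 acid, C8 methylene, C13 phenylthio lactone) | C=C1CC[C@@H]2[C@](C(=O)O)(CCC[C@]2(C)C(=O)OC)[C@H]1CCC1(Sc2ccccc2)CCOC1=O | intermediate
29 | C20 acid chloride of 28 | C=C1CC[C@@H]2[C@](C(=O)Cl)(CCC[C@]2(C)C(=O)OC)[C@H]1CCC1(Sc2ccccc2)CCOC1=O | intermediate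
30 | C20 aldehyde with C13 phenylthio lactone | C=C1CC[C@@H]2[C@](C=O)(CCC[C@]2(C)C(=O)OC)[C@H]1CCC1(Sc2ccccc2)CCOC1=O | intermediate
31 | C13 phenylsulfinyl lactone (sulfoxide of 30) | C=C1CC[C@@H]2[C@](C=O)(CCC[C@]2(C)C(=O)OC)[C@H]1CCC1(S(=O)c2ccccc2)CCOC1=O | intermediate
32 | methyl (4S,5R,9S,10S)-20-oxolabda-8(17),13-dien-16,15-olid-19-oate, CNP0175906.1 | C=C1CC[C@@H]2[C@](C=O)(CCC[C@]2(C)C(=O)OC)[C@H]1CCC1=CCOC1=O | target

**Step count**
Total step count: 20.
Longest linear sequence: 13 steps (steps 1–8 and 16–20).

**The three steps most likely to fail**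

1. **Step 18 (ring contraction).**
 - What may go wrong: the congested chair, with the C11 chain wedged between C1 and C20, may be reached too slowly, so that the ketene acetal fragments into ketene and allyloxide. Closure may also leak through the cis-decalin topography.
 - Fallback (known chemistry; sets out from 11 and 22, comes back at 28): the order of bond formation is inverted. Steglich esterification (EDC·HCl, DMAP, CH2Cl2) joins acid and alcohol to the open allyl ester F1. A conventional acyclic Ireland–Claisen rearrangement (LDA, TMSCl, THF, −78 °C to rt, acidic work-up), in which the allyl fragment enters anti to the axial C5 vinyl group, should give the 2-iodoallyl acid F2 with C9–C10 in place. C9 epimers that arise from incomplete control of the ketene acetal geometry are separated at this stage. 9-BBN (2.2 equiv) adds only to the C5 vinyl group and gives the bis-boron adduct F3. An intramolecular B-alkyl Suzuki–Miyaura coupling onto the C8 iodide (PdCl2(dppf), AsPh3, Cs2CO3, DMF/H2O) then closes ring B as a methylenecyclohexane and returns to 28.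

2. **Step 17 (eight-membered lactonisation).**
 - What may go wrong: intermolecular acylation (diolide and oligomer formation) may outrun the medium-ring closure at the hindered secondary carboxyl group.
 - Fallback (sets out from 11 and 22, comes back at 25): the ester bond is made first, where it is intermolecular and easy, and the medium ring is closed at C7–C8 instead. Steglich esterification gives the open allyl ester F4 (the same compound as F1). 9-BBN adds to the vinyl group only and gives the B-alkyl borane F5. This is added slowly to PdCl2(dppf), AsPh3 and Cs2CO3 in DMF/THF/H2O at high dilution, so that an intramolecular B-alkyl Suzuki–Miyaura coupling closes the eight-membered ring to 25.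

3. **Step 14 (hydrostannation).**
 - What may go wrong: tin may leak to the distal alkyne carbon (poor regiocontrol), because both alkyne carbons carry a CH2 group.
 - Fallback (sets out from 20, comes back at 21): the alkyne is polarised by a carbonyl group before tin is added. MnO2 (CH2Cl2) oxidises the propargylic alcohol to the ynal F6. Hydrostannation of alkynyl carbonyl compounds under Pd(PPh3)4 catalysis is a syn addition that places tin α to the carbonyl group, which should give the α-stannyl enal F7. Luche reduction (NaBH4, CeCl3·7H2O, MeOH, −78 °C) reduces only the aldehyde and returns to 21.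

**Further compounds**
F1 | step 18 | open allyl ester of acid 11 with iodo alcohol 22 | C=C[C@@H]1[C@H](C(=O)OC/C(I)=C\CCC2(Sc3ccccc3)CCOC2=O)CCC[C@]1(C)C(=O)OC
F2 | step 18 | 2-iodoallyl acid (C9–C10 formed, ring B still open between C7 and C8) | C=C[C@@H]1[C@](C(=O)O)(CCC[C@]1(C)C(=O)OC)[C@@H](CCC1(Sc2ccccc2)CCOC1=O)C(I)=C
F3 | step 18 | bis-boron adduct of F2 (C7 B-alkyl-9-BBN, acid as acyloxy-9-BBN) | C1CC2CCCC(C1)B2CC[C@@H]1[C@](C(=O)OB2C3CCCC2CCC3)(CCC[C@]1(C)C(=O)OC)[C@@H](CCC1(Sc2ccccc2)CCOC1=O)C(I)=C
F4 | step 17 | open allyl ester of acid 11 with iodo alcohol 22 (same compound as F1) | C=C[C@@H]1[C@H](C(=O)OC/C(I)=C\CCC2(Sc3ccccc3)CCOC2=O)CCC[C@]1(C)C(=O)OC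
F5 | step 17 | B-alkyl-9-BBN adduct of F4 | C1CC2CCCC(C1)B2CC[C@@H]1[C@H](C(=O)OC/C(I)=C\CCC2(Sc3ccccc3)CCOC2=O)CCC[C@]1(C)C(=O)OC
F6 | step 14 | 5-[2-oxo-3-(phenylsulfanyl)oxolan-3-yl]pent-2-ynal | O=CC#CCCC1(Sc2ccccc2)CCOC1=O
F7 | step 14 | (2E)-5-[2-oxo-3-(phenylsulfanyl)oxolan-3-yl]-2-(tributylstannyl)pent-2-enal | O=C/C([Sn](CCCC)(CCCC)CCCC)=C\CCC1(Sc2ccccc2)CCOC1=O
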